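An easy step came first: I replaced each curve by one constant. These are the flasks, the readings and the questions.

| setting | Wednesday's | Monday's | Tuesday's | Saturday's | Thursday's |
|---|---|---|---|---|---|
| starting material | 0.800 M | 0.480 M | 0.400 M | 0.800 M | 0.800 M |
| reagent | 0.880 M | 0.560 M | 0.880 M | 0.880 M | 2.20 M |
| catalyst | 0.0640 M | 0.0640 M | 0.0640 M | 0.130 M | 0.0640 M |
| time |  |  |  |  | 20 min |

- Wednesday's run (time / min: [starting material] / M): 3.3: 0.614; 6.7: 0.467; 10: 0.383; 13: 0.330; 17: 0.277; 20: 0.258
- Monday's run (time / min: [starting material] / M): 3.3: 0.415; 6.7: 0.334; 10: 0.276; 13: 0.239; 17: 0.205; 20: 0.181
- Tuesday's run (time / min: [starting material] / M): 3.3: 0.301; 6.7: 0.208; 10: 0.147; 13: 0.121; 17: 0.086; 20: 0.073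
- Saturday's run (time / min: [starting material] / M): 3.3: 0.512; 6.7: 0.342; 10: 0.264; 13: 0.214; 17: 0.169; 20: 0.149

(each reading ± 0.004 M)

- Overall: starting material + reagent -> target, with catalyst as catalyst.
- Constant volume, constant temperature.
- Bound and free are read together.
- "The second partner" is reagent.
- An order is taken over about fifteen percent of the charge, up and down.

1. the power of [catalyst] that the first rate follows, about the charge of the Wednesday's run; measure it at two percent of starting material made into target
2. the power of [reagent] that the first rate follows, about the charge of the Wednesday's run; measure it at two percent of starting material made into target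
3. starting material in the Thursday's run at 20 min, as a share of the starting material charged

Each target formed takes one starting material and one reagent, so the two fall together and a rate κ·c(starting material)·c(reagent) integrates in closed form. For Wednesday's run the last reading gives 0.109 /M/min. I call this the mean coefficient, the constant κ that carries a run from its charge to a given point of its curve. It stands in for a curve, so the error it makes has to be checked.

I took reagent first. A first power in reagent leaves κ unchanged when reagent is changed. Tuesday's run gives 0.129 /M/min and Monday's run 0.132 /M/min, alike though their reagent charges differ, so I took a first power.

Catalyst came next. A first power scales κ by the charge ratio, here 2.03 from Wednesday's run to Saturday's run. Saturday's run gives 0.209 /M/min, which makes a power of 0.919. That is a whole-run figure, though. The question stands at 0.0160 M turned, and Wednesday's first reading is already past it at 0.186 M, so I held this power loosely.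

Last came the reagent charge of Thursday's run, where starting material is the limiting reagent, at 0.800 M against 2.20 M. Wednesday's κ leaves 3.04%. But Wednesday's run, with 0.542 M of target made, kept a lower κ than Tuesday's run, which made 0.327 M. Thursday's run makes still more, about 0.776 M, so I expected my share to come out low.

The forecast gave 0.85 for catalyst, 0.9 for reagent and 5% for Thursday's run. That share is above mine, and it rests on a late slowing that it read as one which “suggests mild product inhibition or catalyst decay”.

The flask gave 0.58 for catalyst, 1.0 for reagent and 4.21% for Thursday's run, by these steps:

    active catalyst + starting material + reagent → target + active catalyst (2.934 /M²/min)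
    active catalyst + target ⇌ catalyst-product complex, settled at all times (1.570 /M)
    catalyst + reagent → active catalyst + reagent (0.8820 /M/min)

At two percent turned, Saturday's run went 1.5 times as fast as Wednesday's run, less than its catalyst ratio of 2.03. Put back into the mean coefficient, Thursday's 4.21% means 0.0979 /M/min, below Wednesday's 0.109 /M/min. Carried to Tuesday's run, Wednesday's κ puts target at half of the charge at 8.30 min, later than the 6.97 min at which Tuesday's run reached it.

(The readings were computed for an exercise; scatter was added.)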